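The data were computed with made-up constants.

A small charge of reagent is what ash holds until its last portion at 3.0 min, and the question is what the starting material does meanwhile.

| flask | starting material | reagent | temperature | remark | time |
|---|---|---|---|---|---|
| north | 0.10 M | 2.5 equiv | 60 °C | run made earlier |  |
| north-east | 0.050 M | 2.5 equiv | 60 °C | run made earlier |  |
| elm | 0.10 M (fed, over 3.0 min) | 2.50 equiv |  | the addition at 30 °C, then warmed to 60 °C; the feed brings no volume worth counting | 5.0 min |
| ash | 0.10 M | 2.50 equiv (in portions, 2, over 3.0 min) | 60 °C | first portion at the start, last at 3.0 min | 5.0 min |
| oak | 0.10 M (fed, over 3.0 min) | 2.50 equiv | 60 °C | all else is in the flask from the start; the feed brings no volume worth counting | 5.0 min |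
| maple | 0.10 M | 2.50 equiv | 60 °C | everything together at the start | 5.0 min |
| birch | 0.10 M | 2.50 equiv |  | everything together at the start at 30 °C, warmed to 60 °C at 3.0 min | 5.0 min |

north run (percent of the starting material charged)

| time / min | side product / % | target / % |
|---|---|---|
| 0.417 | 11.4 | 6.0 |
| 0.667 | 16.1 | 10.6 |
| 1.00 | 22.9 | 14.9 |
| 1.33 | 28.8 | 17.1 |
| 2.00 | 37.7 | 23.5 |
| 3.00 | 46.0 | 27.9 |
| 5.00 | 55.7 | 32.2 |

north-east run (percent of the starting material charged)

| time / s | side product / % | target / % |
|---|---|---|
| 10.0 | 4.2 | 2.1 |
| 15.0 | 7.0 | 2.1 |
| 25.0 | 11.4 | 3.3 |
| 30.0 | 12.8 | 4.5 |
| 40.0 | 17.8 | 5.7 |
| 50.0 | 19.6 | 7.1 |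
| 60.0 | 23.2 | 8.5 |

(standard deviation of a reading: 0.5 percentage points)

- the earlier runs do not show what temperature does; that part of a forecast is a guess
- a reading or a percentage of target counts all its forms, free or not

- which flask leads in amount of side product, in percent of the starting material charged ("all alike" within 1.5 percentage points) (elm / ash / oak / maple / birch / all alike)
- how much side product is there at the end, in percent of the starting material charged: elm
- how much side product is there at the end, in percent of the starting material charged: ash
- how much side product is there at the end, in percent of the starting material charged: oak
- how much side product is there at the end, in percent of the starting material charged: maple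
- how much side product is there at the end, in percent of the starting material charged: birch

Starting material leaves by two paths, so the fraction left is the quantity to follow. In the north run at 5.00 min, side product 55.7% and target 32.2% leave a fraction of 12.1%, which reads as a total constant of 0.422 /min. The ratio of side product made to target made, here called the selectivity factor S, is 1.73. It splits that total into 0.268 /min for the side path and 0.155 /min for the target path, the side path being faster.

Dilution tells the two paths apart. At half the concentration, the north-east run shows side product 23.2% after 60.0 s, against 22.9% in the north run at the same time, but target 8.5% against 14.9%. Its ratio of side product to target reads 2.73 against 1.54 in north, a factor of 1.78. Both runs hold 2.5 equiv of reagent, so c(starting material) and c(reagent) fell together, and these readings cannot tell which of the two the target path follows. The reckoning here assumes that S goes inversely with c(reagent).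

Ash starts with half its reagent charge and receives the rest at 3.0 min, so on that assumption S until then is taken as twice the north value. The reckoning made here, with these two constants, leaves 35.5% of the starting material in ash at 3.0 min and ends at 62.9% side product.

The forecast names ash as the leader, saying “half the reagent early favours side product”. It gives ash 65% (range 60% to 69%), which is above the reckoning here, then maple 55.7%, oak 49%, birch 42% and elm 40%.

    starting material + reagent → target (k = 0.0130 /M/s, Ea = 52.0 kJ/mol)
    starting material → side product (k = 0.00480 /s, Ea = 97.0 kJ/mol)
    target ⇌ isomer of the product (K = 0.100, k = 0.0360 /s, Ea = 80.0 kJ/mol, ΔH = 15.0 kJ/mol)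
    reagent + target ⇌ idle adduct, settled at all times (K = 36.0 /M, ΔH = −56.0 kJ/mol)
    (constants at 60 °C)

Ash leads with 64.1%, followed by maple 56.3%, oak 48.8%, elm 36.7% and birch 36.1%. Just before its last addition at 3.00 min, ash held side product 51.8% against target 15.2%, idle adduct counted in, a ratio of 3.41, where the doubled S gives 3.46. The neighbour of ash charged with 0.25 M of starting material has every c(reagent) raised 2.50 times, so on the same assumption S is divided by that factor, and the same reckoning gives 51.0% side product, while that flask holds 53.7%.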